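**Assumption (one line):** 2-bromo-3,3-diethoxyprop-1-ene and 1,4-dichlorobutan-2-one are taken as catalogue chemicals, and the carbinol configuration drawn for the adamantane alcohol is the expected thermodynamic epimer and has no bearing on the route, because that carbon leaves as CO2 in step 8.

## Retrosynthetic overview

1. Numbering: ring A = C1(benzoyl)–C2(=O)–C3–C4(=O)–C5(prenyl)–C9(=O); ring B = C1–C8(Me2)–C7(H)–C6(H2)–C5–C9; Ca = the CH2 on C7; Cb = the CH on C3 that carries the C(CH3)2–O–O unit.
2. Last disconnection: the 1,2-dioxepane (Cb, CMe2, O, O, CH, CH2, C3) and the hydroperoxide are opened to an isopropenyl group on Cb, the C3 prenyl group and two O2 (hydrogen-atom-transfer peroxidation cascade).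
3. Key disconnection: C7–Ca and Cb–C3 together, closing the seven-membered carbocycle C3–C4–C5–C6–C7–Ca–Cb. The enabling feature is that C3 and C7 face each other across rings A and B of the bicyclo[3.3.1]nonane (1,5-related through C4–C5–C6), and the enol oxygen on C4, next to C3, can hold a vinyl ketone under the inner face of C7. The tether (O–CH2–CO–CH=CH2) is consumed: its CH2 becomes the acetyl methyl group.
4. The C7 radical precursor and rings A and B come from an adamantane alcohol, in which a temporary carbon C10 bridges C3 and C7. It is made from a diprenylated acylphloroglucinol by an enantioselective dearomatising annulation, and a retro-aldol reaction opens it again.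
5. Order of ring formation: aromatic ring (becomes ring A) → ring B and the temporary adamantane ring → (adamantane opened) → seven-membered carbocycle → dioxepane.

Key step: step 8

## Route

Step 1
Reactants: 1 2,4,6-trihydroxybenzophenone; 2 prenyl bromide
Product: 3 clusiaphenone B
Conditions: 2 (2.2 equiv), 10% aq. KOH, 0 °C → rt
Reagents that add atoms: none
Why: Base-mediated twofold C-prenylation of the phloroglucinolate (Friedel–Crafts-type C-alkylation) at the two free ring carbons; no stereocentre is formed.

Step 2
Reactants: 4 2-bromo-3,3-diethoxyprop-1-ene; 5 acetone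
Product: 8 3-(diethoxymethyl)-2-methylbut-3-en-2-yl acetate, via vinyllithium 6 (not isolated), via lithium alkoxide 7 (not isolated)
Conditions: n-BuLi, THF, −78 °C; 5; then Ac2O, −78 → 0 °C
Reagents that add atoms: acetic anhydride CC(=O)OC(C)=O
Why: Bromine–lithium exchange gives the α-metalated acrolein acetal 6, its 1,2-addition to acetone gives the tertiary alkoxide 7, and this is acetylated in the flask; no stereocentre is formed.

Step 3
Reactants: 8 3-(diethoxymethyl)-2-methylbut-3-en-2-yl acetate
Product: 9 3-formyl-2-methylbut-3-en-2-yl acetate
Conditions: oxalic acid (5% aq.), THF, rt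
Reagents that add atoms: water O
Why: Acid-catalysed acetal hydrolysis under conditions too mild to ionise the tertiary acetate, which becomes still less labile once the neighbouring alkene is part of an enal; no stereocentre is formed.

Step 4
Reactants: 3 clusiaphenone B; 9 3-formyl-2-methylbut-3-en-2-yl acetate
Product: 12 adamantane alcohol, via dearomatised enal 10 (not isolated), via bicyclic aldehyde 11 (not isolated)
Conditions: 2,7-bis[(O(9)-allylhydrocinchonidinium-N-yl)methyl]naphthalene dibromide (25 mol%), CsOH·H2O (5 equiv), 4 Å molecular sieves, CH2Cl2, −50 °C; aq. NH4Cl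
Reagents that add atoms: none
Why: Alkylative dearomatisation–annulation under chiral phase-transfer catalysis (conjugate addition with loss of acetate, intramolecular Michael addition, aldol reaction): the ammonium–phenolate ion pair selects one of the two enantiotopic faces of a prenyl-bearing ring carbon for attack on the methylene of 9 and so sets C5 in 10, the benzoyl-bearing carbon then adds to the β,β-dimethyl enal to close ring B (C1–C8, giving 11) and the last nucleophilic ring carbon closes the aldol (C3–C10), so that C1, C3 and C7 are dictated by the cage and follow from C5.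

Step 5
Reactants: 12 adamantane alcohol; 13 1,4-dichlorobutan-2-one
Product: 15 tethered aldehyde, via potassium enolate 14 (not isolated)
Conditions: KN(SiMe3)2 (1.05 equiv), THF, −78 → 0 °C; then 13 (1.5 equiv), 18-crown-6, 0 °C → rt
Reagents that add atoms: none
Why: Retro-aldol cleavage of the C3–C10 bond of the potassium alkoxide of 12 (driven by formation of the stabilised β-diketonate 14) unveils the aldehyde on the inner (endo) face of C7, and Williamson-type O-alkylation of this dissociated, C3-substituted potassium enolate by the α-chloro ketone end of 13 is expected at the less hindered C4 oxygen; no stereocentre is formed, and C7 is in any case planarised in step 8.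

Step 6
Reactants: 15 tethered aldehyde
Product: 16 tethered carboxylic acid
Conditions: NaClO2, NaH2PO4, 2-methyl-2-butene, t-BuOH/H2O, 0 °C → rt
Reagents that add atoms: sodium chlorite [Na+].[O-]Cl=O
Why: Pinnick oxidation with 2-methyl-2-butene as hypochlorite scavenger should spare the prenyl groups, the vinylogous ester and the β-chloro ketone; no stereocentre is affected.

Step 7
Reactants: 16 tethered carboxylic acid
Product: 17 N-acyloxyphthalimide
Conditions: N-hydroxyphthalimide, N,N'-diisopropylcarbodiimide, CH2Cl2, 0 °C → rt
Reagents that add atoms: N-hydroxyphthalimide O=C1N(O)C(=O)c2ccccc12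
Why: Carbodiimide esterification (Steglich-type, run without a nucleophilic amine so that the β-chloro ketone is not eliminated) gives the redox-active ester, and the alkylated enol cannot attack the activated carboxyl group; no stereocentre is affected.

Step 8
Reactants: 17 N-acyloxyphthalimide
Product: 19 homoadamantane methyl ketone, via vinyl ketone 18 (not isolated)
Conditions: Et3N (1.1 equiv), CH2Cl2, 0 °C; then Ru(bpy)3(PF6)2 (2 mol%), Hantzsch ester (1.5 equiv, slow addition), degassed CH2Cl2 (5 mM), blue LEDs, rt
Reagents that add atoms: none
Why: Proposed new method: Et3N unmasks the vinyl ketone 18; monovalent ruthenium (from reductive quenching of photoexcited Ru(bpy)3(PF6)2 by the Hantzsch ester) reduces the N-acyloxyphthalimide, which loses CO2 and phthalimide anion to give the C7 radical, this adds 9-endo-trig to the enone terminus held under it by the O4 tether (C7–Ca), the α-keto radical at Cb adds 6-endo-trig to C3 of the enol ether (Cb–C3, the same bond closing the seven-membered carbocycle), and the C4 α-alkoxy radical fragments by β-scission of O–CH2 to the C4 ketone and a primary α-keto radical (the former tether carbon, now the acetyl methyl), which takes a hydrogen atom from the Hantzsch ester. The closest known reactions are the reductive Giese coupling of redox-active esters with enones under Ru(bpy)3(PF6)2/Hantzsch ester photocatalysis, the addition of α-carbonyl radicals to enol ethers, and the β-fragmentation of α-alkoxyalkyl radicals that expel a stabilised carbon radical; their combination into a tether-relayed annulation is new. Stereocontrol: the C7 radical is planar, so the C7 configuration of 17 is irrelevant, and a chain anchored on O4 can reach only the face of C7 that looks at C3 (the outer face is beyond its reach); C3 can be bridged only on that same face; at Cb the acetyl carbon is still tied to O4 when the Cb–C3 bond forms and so lies on the C4/C6 flank, which is also the less hindered one (C6H2 on this side, a C8 methyl on the other), and this centre could be equilibrated α to the ketone if needed. The step needs each radical to find its intramolecular partner before it is reduced: polarity matching (nucleophilic alkyl radical with enone, electrophilic α-keto radical with electron-rich enol ether), high dilution and slow addition of the Hantzsch ester should secure this, and relief of the bridged six-membered ether ring drives the final fragmentation.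

Step 9
Reactants: 19 homoadamantane methyl ketone
Product: 20 isopropenyl homoadamantane
Conditions: Zn, CH2Br2, TiCl4, THF/CH2Cl2, 0 °C → rt
Reagents that add atoms: dibromomethane BrCBr
Why: Takai–Lombardo methylenation with the non-basic zinc/titanium methylene reagent should occur at the only ketone that is not flanked by a quaternary carbon (the ring ketones and the benzoyl group all are), without epimerising the α-stereocentre Cb.

Step 10
Reactants: 20 isopropenyl homoadamantane
Product: 22 target CNP0215795.1, via silyl peroxide 21 (not isolated)
Conditions: Co(thd)2 (bis(2,2,6,6-tetramethylheptane-3,5-dionato)cobalt, 10 mol%), Et3SiH (2 equiv), O2 (1 atm), ClCH2CH2Cl, rt; then HCl (cat.), MeOH, 0 °C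
Reagents that add atoms: dioxygen O=O
Why: Mukaiyama–Isayama peroxidation: hydrogen-atom transfer from the cobalt hydride formed from Co(thd)2 and Et3SiH to the 1,1-disubstituted alkene (faster than to the trisubstituted prenyl groups) gives the tertiary radical, O2 trapping gives a peroxyl radical that closes the 1,2-dioxepane by 7-exo-trig addition to the C3 prenyl group (new stereocentre set by the rigid cage, side chain pseudo-equatorial, its hydrogen expected cis to the Cb hydrogen as the target requires), the new tertiary radical takes up a second O2 and is released as the triethylsilyl peroxide 21, which methanolic acid cleaves to the hydroperoxide.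

## Compound list

1 | 2,4,6-trihydroxybenzophenone | O=C(c1ccccc1)c1c(O)cc(O)cc1O | starting material
2 | prenyl bromide (1-bromo-3-methylbut-2-ene) | CC(C)=CCBr | starting material
3 | clusiaphenone B (2,4,6-trihydroxy-3,5-diprenylbenzophenone) | CC(C)=CCc1c(O)c(CC=C(C)C)c(O)c(C(=O)c2ccccc2)c1O | intermediate
4 | 2-bromo-3,3-diethoxyprop-1-ene | C=C(Br)C(OCC)OCC | starting material
5 | acetone | CC(C)=O | starting material
6 | (3,3-diethoxyprop-1-en-2-yl)lithium | [Li]C(=C)C(OCC)OCC | intermediate
7 | lithium 3-(diethoxymethyl)-2-methylbut-3-en-2-olate | [Li+].[O-]C(C)(C)C(=C)C(OCC)OCC | intermediate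
8 | 3-(diethoxymethyl)-2-methylbut-3-en-2-yl acetate | CCOC(OCC)C(=C)C(C)(C)OC(C)=O | intermediate
9 | 3-formyl-2-methylbut-3-en-2-yl acetate | CC(=O)OC(C)(C)C(=C)C=O | intermediate
10 | dearomatised enal: 2-benzoyl-3,5-dihydroxy-4,6-diprenyl-6-(2-formyl-3-methylbut-2-enyl)cyclohexa-2,4-dienone, quaternary C5 as in the target | CC(C)=CC[C@]1(CC(C=O)=C(C)C)C(=O)C(CC=C(C)C)=C(O)C(C(=O)c2ccccc2)=C1O | intermediate
11 | bicyclic aldehyde: 1-benzoyl-4-hydroxy-8,8-dimethyl-3,5-diprenyl-2,9-dioxobicyclo[3.3.1]non-3-ene-7-carbaldehyde, formyl group cis to the C2–C3–C4 bridge (formed as its cesium enolate in step 4; neutral enol drawn) | CC(C)=CC[C@]12C[C@H](C=O)C(C)(C)[C@@](C(=O)c3ccccc3)(C2=O)C(=O)C(CC=C(C)C)=C1O | intermediate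
12 | adamantane alcohol: 1-benzoyl-10-hydroxy-8,8-dimethyl-3,5-diprenyladamantane-2,4,9-trione (C10 bridges C3 and C7; hydroxyl on the C4/C6 side) | CC(C)=CC[C@]12C[C@@H]3[C@H](O)[C@](CC=C(C)C)(C1=O)C(=O)[C@](C(=O)c1ccccc1)(C2=O)C3(C)C | intermediate
13 | 1,4-dichlorobutan-2-one | ClCCC(=O)CCl | starting material
14 | potassium enolate of 11: potassium C2–C3–C4 β-diketonate of the ring-opened aldehyde, formyl group on the inner face of C7 | CC(C)=CC[C@]12C[C@H](C=O)C(C)(C)[C@@](C(=O)c3ccccc3)(C2=O)C(=O)C(CC=C(C)C)=C1[O-].[K+] | intermediate
15 | tethered aldehyde: 11 with the C4 enol oxygen alkylated by a 4-chloro-2-oxobutyl group | CC(C)=CC[C@]12C[C@H](C=O)C(C)(C)[C@@](C(=O)c3ccccc3)(C2=O)C(=O)C(CC=C(C)C)=C1OCC(=O)CCCl | intermediate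
16 | tethered carboxylic acid (carboxyl group on the inner face of C7) | CC(C)=CC[C@]12C[C@H](C(=O)O)C(C)(C)[C@@](C(=O)c3ccccc3)(C2=O)C(=O)C(CC=C(C)C)=C1OCC(=O)CCCl | intermediate
17 | N-acyloxyphthalimide (redox-active ester of 16) | CC(C)=CC[C@]12C[C@H](C(=O)ON3C(=O)c4ccccc4C3=O)C(C)(C)[C@@](C(=O)c3ccccc3)(C2=O)C(=O)C(CC=C(C)C)=C1OCC(=O)CCCl | intermediate
18 | vinyl ketone: 17 with the C4 oxygen carrying a 2-oxobut-3-enyl group | CC(C)=CC[C@]12C[C@H](C(=O)ON3C(=O)c4ccccc4C3=O)C(C)(C)[C@@](C(=O)c3ccccc3)(C2=O)C(=O)C(CC=C(C)C)=C1OCC(=O)C=C | intermediate
19 | homoadamantane methyl ketone: 1-benzoyl-3,5-diprenyl-8,8-dimethyl core with the C7–Ca(H2)–Cb(H)(acetyl)–C3 bridge, acetyl on the C4/C6 flank | CC(C)=CC[C@]12C[C@@H]3C[C@H](C(C)=O)[C@](CC=C(C)C)(C1=O)C(=O)[C@](C(=O)c1ccccc1)(C2=O)C3(C)C | intermediate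
20 | isopropenyl homoadamantane (19 with C(CH3)=CH2 in place of acetyl) | CC(C)=CC[C@]12C[C@@H]3C[C@H](C(C)=C)[C@](CC=C(C)C)(C1=O)C(=O)[C@](C(=O)c1ccccc1)(C2=O)C3(C)C | intermediate
21 | triethylsilyl peroxide of the target | CC(C)=CC[C@]12C[C@@H]3C[C@@H]4C(C)(C)OO[C@H](C(C)(C)OO[Si](CC)(CC)CC)C[C@@]4(C1=O)C(=O)[C@](C(=O)c1ccccc1)(C2=O)C3(C)C | intermediate
22 | CNP0215795.1 | CC(C)=CC[C@]12C[C@@H]3C[C@@H]4C(C)(C)OO[C@H](C(C)(C)OO)C[C@@]4(C1=O)C(=O)[C@](C(=O)c1ccccc1)(C2=O)C3(C)C | target

## Step count and risks

Total step count: 10. Longest linear sequence: 9 steps (4 → 22, steps 2–10).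

**Step 8 (proposed new method).** The cascade may stall if the C7 radical is lost before it reaches the enone (hydrogen transfer from the Hantzsch ester or from the tether CH2, transannular attack on C3), or if the α-keto radical is reduced before it closes onto C3. The fallback uses known chemistry and makes the two bridge bonds one at a time. It sets out from 12: retro-aldol opening with LiN(SiMe3)2 and addition of vinylmagnesium bromide/CeCl3 to the liberated aldehyde should give the allylic alcohol F1. Ac2O/DMAP should give the diacetate F2. Tsuji deoxygenation (Pd(OAc)2, PBu3, ammonium formate, dioxane) followed by K2CO3/MeOH should give the 7-endo-allyl enol F3. Cross-metathesis with 2-methyl-2-butene (second-generation Grubbs catalyst, RuCl2(H2IMes)(PCy3)(=CHPh)) should give the 7-endo-prenyl enol F4. Oxidative radical cyclisation with Mn(OAc)3·2H2O and Cu(OAc)2·H2O in AcOH (C3 radical, 7-exo-trig addition to the C7 prenyl group, copper-mediated elimination to the less substituted alkene) comes back to the route at 20.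

**Step 10.** Hydrogen-atom transfer may not discriminate well between the isopropenyl group and the two prenyl groups, the peroxyl radical may be intercepted as the silyl peroxide before the slow seven-membered closure, and facial selectivity at the new peroxide carbon may be poor. The fallback separates peroxide installation from ring closure. It sets out from 20: the same Co(thd)2/Et3SiH/O2 system, stopped at the uncyclised stage, should give the open-chain silyl peroxide F5. HCl/MeOH should give the tertiary hydroperoxide F6. A reductant-free peroxyl-radical chain (di-tert-butyl hyponitrite as initiator, O2, benzene, rt) then has time for the 7-exo closure and second O2 capture, and comes back at 22.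

**Step 4.** The ion pair may give low or opposite asymmetric induction in the first C–C bond formation, which fixes the absolute configuration of the whole route. The fallback replaces asymmetric catalysis by resolution. It sets out from 3 and 9: LiN(SiMe3)2 in THF (−78 → 0 °C, no chiral catalyst) should give 12 together with the enantiomeric adamantane alcohol F7. Preparative chromatography on a chiral stationary phase (cellulose tris(3,5-dimethylphenylcarbamate)) separates them, and the route is re-entered at 12.

Further compounds
F1 | step 8 | allylic alcohol (7-endo-(1-hydroxyprop-2-enyl) enol, carbinol epimers) | CC(C)=CC[C@]12C[C@H](C(O)C=C)C(C)(C)[C@@](C(=O)c3ccccc3)(C2=O)C(=O)C(CC=C(C)C)=C1O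
F2 | step 8 | diacetate (allylic acetate and C4 enol acetate) | CC(C)=CC[C@]12C[C@H](C(OC(C)=O)C=C)C(C)(C)[C@@](C(=O)c3ccccc3)(C2=O)C(=O)C(CC=C(C)C)=C1OC(C)=O
F3 | step 8 | 7-endo-allyl enol | CC(C)=CC[C@]12C[C@H](CC=C)C(C)(C)[C@@](C(=O)c3ccccc3)(C2=O)C(=O)C(CC=C(C)C)=C1O
F4 | step 8 | 7-endo-prenyl enol | CC(C)=CC[C@]12C[C@H](CC=C(C)C)C(C)(C)[C@@](C(=O)c3ccccc3)(C2=O)C(=O)C(CC=C(C)C)=C1O
F5 | step 10 | open-chain silyl peroxide | CC(C)=CC[C@]12C[C@@H]3C[C@H](C(C)(C)OO[Si](CC)(CC)CC)[C@](CC=C(C)C)(C1=O)C(=O)[C@](C(=O)c1ccccc1)(C2=O)C3(C)C
F6 | step 10 | tertiary hydroperoxide | CC(C)=CC[C@]12C[C@@H]3C[C@H](C(C)(C)OO)[C@](CC=C(C)C)(C1=O)C(=O)[C@](C(=O)c1ccccc1)(C2=O)C3(C)C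
F7 | step 4 | enantiomeric adamantane alcohol | CC(C)=CC[C@@]12C[C@H]3[C@@H](O)[C@@](CC=C(C)C)(C1=O)C(=O)[C@@](C(=O)c1ccccc1)(C2=O)C3(C)C
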